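## Retrosynthetic overview

1. The target comes from silyl ether 12 by a final desilylation/acetylation at the CH2O group on C‑4.
2. Bicycle 12 comes from acyclic pentaene 11 by an intramolecular vinylallene Diels–Alder reaction. Rings A and B close together (C‑5–C‑10 and C‑8–C‑9 bonds), and the 6,8(17)‑diene, C‑5, C‑9 and C‑10 arise in the same step.
3. The vinylallene of 11 is built on aldehyde 9 by Takai iodo‑olefination and allenyl Stille coupling.
4. The C‑4 quaternary centre of 9 comes from a Sharpless epoxide by the Yamamoto epoxy silyl ether rearrangement.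
5. The chain is joined by copper‑catalysed coupling of enynol 4 with allylic bromide 3 (from methyl geranate). The linking alkyne is saturated later.

Assumption: ring positions are cited with labdane numbering (C‑4 carries CH3/CH2O, C‑5/C‑10 are the ring fusion, C‑9 carries the side chain, C‑8 the methylidene); methyl geranate and (E)‑3‑methylpent‑2‑en‑4‑yn‑1‑ol are bought.

## Route

Step 1
Reactants: 1 methyl (2E)-3,7-dimethylocta-2,6-dienoate (methyl geranate)
Product: 2 methyl (2E,6E)-8-hydroxy-3,7-dimethylocta-2,6-dienoate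
Conditions: SeO2 (cat.), t-BuOOH, salicylic acid (cat.), CH2Cl2, rt
Reagents that add atoms: tert-butyl hydroperoxide CC(C)(C)OO
Why: Riley allylic oxidation in its catalytic SeO2/t-BuOOH form (ene reaction then [2,3] shift) attacks the electron-rich 6,7-alkene rather than the enoate and oxidises only the (E)-methyl group, which fixes the 6E geometry of the later dienophile.

Step 2
Reactants: 2 methyl (2E,6E)-8-hydroxy-3,7-dimethylocta-2,6-dienoate
Product: 3 methyl (2E,6E)-8-bromo-3,7-dimethylocta-2,6-dienoate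
Conditions: CBr4, PPh3, CH2Cl2, 0 °C
Reagents that add atoms: carbon tetrabromide BrC(Br)(Br)Br
Why: Appel bromination converts the primary allylic alcohol into the bromide under neutral conditions without allylic transposition or loss of alkene geometry.

Step 3
Reactants: 3 methyl (2E,6E)-8-bromo-3,7-dimethylocta-2,6-dienoate; 4 (2E)-3-methylpent-2-en-4-yn-1-ol
Product: 5 methyl (2E,6E,11E)-13-hydroxy-3,7,11-trimethyltrideca-2,6,11-trien-9-ynoate
Conditions: CuI (10 mol %), n-Bu4NI (10 mol %), K2CO3, DMF, rt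
Reagents that add atoms: none
Why: Copper-catalysed coupling of a terminal alkyne with a primary allylic bromide (copper acetylide SN2 allylation) gives the skipped enyne at the unhindered CH2 with retention of the 6E alkene, and the free alcohol and the ester are tolerated.

Step 4
Reactants: 5 methyl (2E,6E,11E)-13-hydroxy-3,7,11-trimethyltrideca-2,6,11-trien-9-ynoate
Product: 6 methyl (2E,6E)-10-[(2R,3R)-3-(hydroxymethyl)-2-methyloxiran-2-yl]-3,7-dimethyldeca-2,6-dien-9-ynoate
Conditions: Ti(OiPr)4 (10 mol %), D-(−)-diisopropyl tartrate (12 mol %), t-BuOOH, 4 Å MS, CH2Cl2, −20 °C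
Reagents that add atoms: tert-butyl hydroperoxide CC(C)(C)OO
Why: Sharpless asymmetric epoxidation touches only the allylic-alcohol alkene, and with D-(−)-tartrate the (E)-alcohol gives the (2R,3R)-epoxide (mirror image of the (2S,3S) series that L-(+)-tartrate gives with geraniol), which stores the configuration of the future C-4 (about 90–95 % ee expected).

Step 5
Reactants: 6 methyl (2E,6E)-10-[(2R,3R)-3-(hydroxymethyl)-2-methyloxiran-2-yl]-3,7-dimethyldeca-2,6-dien-9-ynoate
Product: 7 methyl (2E,6E)-10-[(2R,3R)-3-({[tert-butyl(dimethyl)silyl]oxy}methyl)-2-methyloxiran-2-yl]-3,7-dimethyldeca-2,6-dien-9-ynoate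
Conditions: TBSCl, imidazole, DMF, 0 °C to rt
Reagents that add atoms: tert-butyldimethylsilyl chloride CC(C)(C)[Si](C)(C)Cl
Why: Standard silylation of the primary alcohol provides the siloxymethyl group that the later rearrangement needs as migrating group, and no stereocentre is touched.

Step 6
Reactants: 7 methyl (2E,6E)-10-[(2R,3R)-3-({[tert-butyl(dimethyl)silyl]oxy}methyl)-2-methyloxiran-2-yl]-3,7-dimethyldeca-2,6-dien-9-ynoate
Product: 8 methyl (2E,6E)-10-[(2R,3R)-3-({[tert-butyl(dimethyl)silyl]oxy}methyl)-2-methyloxiran-2-yl]-3,7-dimethyldeca-2,6-dienoate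
Conditions: H2 (1–3 atm), RhCl(PPh3)3 (10 mol %), PhH/EtOH, rt
Reagents that add atoms: none
Why: Homogeneous hydrogenation with Wilkinson's catalyst reduces the internal alkyne (and the cis-alkene formed from it) to CH2CH2, while the two trisubstituted alkenes, the epoxide and the silyl ether are expected to survive.

Step 7
Reactants: 8 methyl (2E,6E)-10-[(2R,3R)-3-({[tert-butyl(dimethyl)silyl]oxy}methyl)-2-methyloxiran-2-yl]-3,7-dimethyldeca-2,6-dienoate
Product: 9 methyl (2E,6E,11R)-11-({[tert-butyl(dimethyl)silyl]oxy}methyl)-3,7,11-trimethyl-12-oxododeca-2,6-dienoate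
Conditions: methylaluminium bis(4-bromo-2,6-di-tert-butylphenoxide) (MABR, 20 mol %), CH2Cl2, −78 to −20 °C
Reagents that add atoms: none
Why: Yamamoto rearrangement of an epoxy silyl ether (semipinacol type) opens the epoxide at the tertiary carbon while the siloxymethyl group shifts 1,2 anti to the breaking C–O bond, so the epoxide configuration is passed with inversion to the 11R quaternary aldehyde carbon (future C-4, with CHO as future C-5 and CH2OTBS as future C-18).

Step 8
Reactants: 9 methyl (2E,6E,11R)-11-({[tert-butyl(dimethyl)silyl]oxy}methyl)-3,7,11-trimethyl-12-oxododeca-2,6-dienoate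
Product: 10 methyl (2E,6E,11S,12E)-11-({[tert-butyl(dimethyl)silyl]oxy}methyl)-13-iodo-3,7,11-trimethyltrideca-2,6,12-trienoate
Conditions: CrCl2 (6 equiv), CHI3 (2 equiv), THF/dioxane, 0 °C to rt
Reagents that add atoms: iodoform IC(I)I
Why: Takai olefination converts the non-enolisable α-quaternary aldehyde into the (E)-vinyl iodide with high E selectivity and leaves ester, silyl ether and alkenes alone (the descriptor changes from R to S only because the priorities change).

Step 9
Reactants: 10 methyl (2E,6E,11S,12E)-11-({[tert-butyl(dimethyl)silyl]oxy}methyl)-13-iodo-3,7,11-trimethyltrideca-2,6,12-trienoate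
Product: 11 methyl (2E,6E,11S,12E)-11-({[tert-butyl(dimethyl)silyl]oxy}methyl)-3,7,11-trimethylhexadeca-2,6,12,14,15-pentaenoate
Conditions: tributyl(propa-1,2-dienyl)stannane, Pd2(dba)3 (2.5 mol %), AsPh3, CuI (10 mol %), DMF, rt
Reagents that add atoms: tributyl(propa-1,2-dien-1-yl)stannane C=C=C[Sn](CCCC)(CCCC)CCCC
Why: Stille coupling of the allenylstannane with the vinyl iodide transfers the allenyl group with retention of the 12E geometry and gives the conjugated vinylallene at room temperature, below the onset of cycloaddition.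

Step 10
Reactants: 11 methyl (2E,6E,11S,12E)-11-({[tert-butyl(dimethyl)silyl]oxy}methyl)-3,7,11-trimethylhexadeca-2,6,12,14,15-pentaenoate
Product: 12 methyl (2E)-5-[(1R,4aS,5S,8aS)-5-({[tert-butyl(dimethyl)silyl]oxy}methyl)-5,8a-dimethyl-2-methylidene-1,2,4a,5,6,7,8,8a-octahydronaphthalen-1-yl]-3-methylpent-2-enoate
Conditions: PhMe (0.01 M), BHT (cat.), 140 °C, sealed tube
Reagents that add atoms: none
Why: Thermal intramolecular Diels–Alder reaction of a vinylallene, in which the allene keeps its C=CH2 so the 6,8(17)-diene is formed directly: the chair-like anti (tether-exo) transition state gives the trans ring fusion, suprafacial addition to the 6E alkene places the side chain cis to the angular methyl, and the diene face is selected by C-4 with the methyl group in the crowded inside (axial) position and the CH2OTBS group anti (equatorial), which sets C-5 (S), C-10 (S) and C-9 (R); cis-fused and wrong-face isomers are removed by chromatography.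

Step 11
Reactants: 12 methyl (2E)-5-[(1R,4aS,5S,8aS)-5-({[tert-butyl(dimethyl)silyl]oxy}methyl)-5,8a-dimethyl-2-methylidene-1,2,4a,5,6,7,8,8a-octahydronaphthalen-1-yl]-3-methylpent-2-enoate
Product: 14 methyl (2E)-5-[(1R,4aS,5S,8aS)-5-(acetoxymethyl)-5,8a-dimethyl-2-methylidene-1,2,4a,5,6,7,8,8a-octahydronaphthalen-1-yl]-3-methylpent-2-enoate, via primary alcohol 13 (not isolated)
Conditions: TBAF, THF, 0 °C; then Ac2O, DMAP (cat.), rt
Reagents that add atoms: acetic anhydride CC(=O)OC(C)=O
Why: Fluoride desilylation followed by in-flask DMAP-catalysed acetylation of the released alkoxide avoids acid, so the acid-sensitive exocyclic diene, the methyl ester and all four stereocentres are untouched.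

## Compound list

1 | methyl (2E)-3,7-dimethylocta-2,6-dienoate (methyl geranate) | CC(C)=CCC/C(C)=C/C(=O)OC | starting material
2 | methyl (2E,6E)-8-hydroxy-3,7-dimethylocta-2,6-dienoate | OC/C(C)=C/CC/C(C)=C/C(=O)OC | intermediate
3 | methyl (2E,6E)-8-bromo-3,7-dimethylocta-2,6-dienoate | BrC/C(C)=C/CC/C(C)=C/C(=O)OC | intermediate
4 | (2E)-3-methylpent-2-en-4-yn-1-ol | C#C/C(C)=C/CO | starting material
5 | methyl (2E,6E,11E)-13-hydroxy-3,7,11-trimethyltrideca-2,6,11-trien-9-ynoate | OC/C=C(C)/C#CC/C(C)=C/CC/C(C)=C/C(=O)OC | intermediate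
6 | methyl (2E,6E)-10-[(2R,3R)-3-(hydroxymethyl)-2-methyloxiran-2-yl]-3,7-dimethyldeca-2,6-dien-9-ynoate | OC[C@H]1O[C@]1(C)C#CC/C(C)=C/CC/C(C)=C/C(=O)OC | intermediate
7 | methyl (2E,6E)-10-[(2R,3R)-3-({[tert-butyl(dimethyl)silyl]oxy}methyl)-2-methyloxiran-2-yl]-3,7-dimethyldeca-2,6-dien-9-ynoate | CC(C)(C)[Si](C)(C)OC[C@H]1O[C@]1(C)C#CC/C(C)=C/CC/C(C)=C/C(=O)OC | intermediate
8 | methyl (2E,6E)-10-[(2R,3R)-3-({[tert-butyl(dimethyl)silyl]oxy}methyl)-2-methyloxiran-2-yl]-3,7-dimethyldeca-2,6-dienoate | CC(C)(C)[Si](C)(C)OC[C@H]1O[C@]1(C)CCC/C(C)=C/CC/C(C)=C/C(=O)OC | intermediate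
9 | methyl (2E,6E,11R)-11-({[tert-butyl(dimethyl)silyl]oxy}methyl)-3,7,11-trimethyl-12-oxododeca-2,6-dienoate | O=C[C@@](C)(CO[Si](C)(C)C(C)(C)C)CCC/C(C)=C/CC/C(C)=C/C(=O)OC | intermediate
10 | methyl (2E,6E,11S,12E)-11-({[tert-butyl(dimethyl)silyl]oxy}methyl)-13-iodo-3,7,11-trimethyltrideca-2,6,12-trienoate | I/C=C/[C@@](C)(CO[Si](C)(C)C(C)(C)C)CCC/C(C)=C/CC/C(C)=C/C(=O)OC | intermediate
11 | methyl (2E,6E,11S,12E)-11-({[tert-butyl(dimethyl)silyl]oxy}methyl)-3,7,11-trimethylhexadeca-2,6,12,14,15-pentaenoate | C=C=C/C=C/[C@@](C)(CO[Si](C)(C)C(C)(C)C)CCC/C(C)=C/CC/C(C)=C/C(=O)OC | intermediate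
12 | methyl (2E)-5-[(1R,4aS,5S,8aS)-5-({[tert-butyl(dimethyl)silyl]oxy}methyl)-5,8a-dimethyl-2-methylidene-1,2,4a,5,6,7,8,8a-octahydronaphthalen-1-yl]-3-methylpent-2-enoate | C=C1C=C[C@@H]2[C@@](C)(CO[Si](C)(C)C(C)(C)C)CCC[C@@]2(C)[C@@H]1CC/C(C)=C/C(=O)OC | intermediate
13 | methyl (2E)-5-[(1R,4aS,5S,8aS)-5-(hydroxymethyl)-5,8a-dimethyl-2-methylidene-1,2,4a,5,6,7,8,8a-octahydronaphthalen-1-yl]-3-methylpent-2-enoate | C=C1C=C[C@@H]2[C@@](C)(CO)CCC[C@@]2(C)[C@@H]1CC/C(C)=C/C(=O)OC | intermediate
14 | methyl (2E)-5-[(1R,4aS,5S,8aS)-5-(acetoxymethyl)-5,8a-dimethyl-2-methylidene-1,2,4a,5,6,7,8,8a-octahydronaphthalen-1-yl]-3-methylpent-2-enoate (CNP0148290.1) | C=C1C=C[C@@H]2[C@@](C)(COC(C)=O)CCC[C@@]2(C)[C@@H]1CC/C(C)=C/C(=O)OC | target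

## Step count and risks

Total step count: 11.
Longest linear sequence: 11 steps (1 to 14; enynol 4 enters at step 3).

Steps most likely to fail:

**Step 10 (intramolecular Diels–Alder).** The dienophile is an unactivated trisubstituted alkene. The face selectivity rests only on methyl versus CH2OTBS at C‑4, which I expect to be modest (about 2–3:1), and cis‑fused adducts can also form, so the desired isomer may be only about half of the mixture.

Fallback: make the C‑18 group α‑branched before the cycloaddition, so that it cannot occupy the inside position. It sets out from 11 and comes back at 13. Desilylation of 11 with TBAF gives methyl (2E,6E,11S,12E)-11-(hydroxymethyl)-3,7,11-trimethylhexadeca-2,6,12,14,15-pentaenoate F1. Dess–Martin oxidation gives methyl (2E,6E,11S,12E)-11-formyl-3,7,11-trimethylhexadeca-2,6,12,14,15-pentaenoate F2. Trimethyl orthoformate with PPTS in methanol gives methyl (2E,6E,11S,12E)-11-(dimethoxymethyl)-3,7,11-trimethylhexadeca-2,6,12,14,15-pentaenoate F3. Heating F3 as in step 10 should give methyl (2E)-5-[(1R,4aS,5S,8aS)-5-(dimethoxymethyl)-5,8a-dimethyl-2-methylidene-1,2,4a,5,6,7,8,8a-octahydronaphthalen-1-yl]-3-methylpent-2-enoate F4 with much higher face selectivity, because an acetal carbon in the inside position would clash with both H‑6 and the incoming angular methyl. Mild hydrolysis (LiBF4, wet MeCN) gives methyl (2E)-5-[(1R,4aS,5S,8aS)-5-formyl-5,8a-dimethyl-2-methylidene-1,2,4a,5,6,7,8,8a-octahydronaphthalen-1-yl]-3-methylpent-2-enoate F5. NaBH4 in MeOH at 0 °C then gives alcohol 13, which is acetylated as in step 11. This fallback does not improve the trans/cis ratio.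

**Step 6 (selective hydrogenation).** The alkyne sits next to a quaternary epoxide carbon, so the reduction may stall at the hindered cis‑alkene or, if forced, start to reduce the trisubstituted alkenes.

Fallback: join the fragments by B‑alkyl Suzuki coupling so that no alkyne has to be reduced. It sets out from 3 and comes back at 9. Stille coupling of 3 with tributyl(vinyl)stannane gives methyl (2E,6E)-3,7-dimethyldeca-2,6,9-trienoate F6. Hydroboration of its terminal alkene with 9‑BBN gives methyl (2E,6E)-10-(9-borabicyclo[3.3.1]nonan-9-yl)-3,7-dimethyldeca-2,6-dienoate F7, used in the flask. Suzuki–Miyaura coupling (PdCl2(dppf), AsPh3, Cs2CO3, DMF/H2O) with (2Z)-3-iodobut-2-en-1-ol F8 (made from but‑2‑yn‑1‑ol with Red‑Al, then I2) gives methyl (2E,6E,11Z)-13-hydroxy-3,7,11-trimethyltrideca-2,6,11-trienoate F9. Sharpless epoxidation of this (Z)-alcohol with L‑(+)‑diisopropyl tartrate gives methyl (2E,6E)-10-[(2R,3S)-3-(hydroxymethyl)-2-methyloxiran-2-yl]-3,7-dimethyldeca-2,6-dienoate F10. Silylation gives methyl (2E,6E)-10-[(2R,3S)-3-({[tert-butyl(dimethyl)silyl]oxy}methyl)-2-methyloxiran-2-yl]-3,7-dimethyldeca-2,6-dienoate F11. The MABR rearrangement of F11 gives the same aldehyde 9, because the quaternary epoxide carbon has the same configuration and the other epoxide carbon becomes the CHO group.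

**Step 9 (allenyl Stille coupling).** Propargyl‑transfer (1,4‑enyne) by‑products and slow coupling at the neopentyl‑type vinyl iodide are possible.

Fallback: build the allene by reductive transposition instead of coupling. It sets out from 10 and comes back at 11. Sonogashira coupling of 10 with prop‑2‑yn‑1‑ol (PdCl2(PPh3)2, CuI, Et3N) gives methyl (2E,6E,11S,12E)-11-({[tert-butyl(dimethyl)silyl]oxy}methyl)-16-hydroxy-3,7,11-trimethylhexadeca-2,6,12-trien-14-ynoate F12. Myers allene synthesis (2‑nitrobenzenesulfonylhydrazide, PPh3, DEAD, THF, −15 °C to rt) then converts the propargylic alcohol through the diazene into the terminal allene 11.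

Further compounds
F1 | step 10 | methyl (2E,6E,11S,12E)-11-(hydroxymethyl)-3,7,11-trimethylhexadeca-2,6,12,14,15-pentaenoate | C=C=C/C=C/[C@@](C)(CO)CCC/C(C)=C/CC/C(C)=C/C(=O)OC
F2 | step 10 | methyl (2E,6E,11S,12E)-11-formyl-3,7,11-trimethylhexadeca-2,6,12,14,15-pentaenoate | C=C=C/C=C/[C@@](C)(C=O)CCC/C(C)=C/CC/C(C)=C/C(=O)OC
F3 | step 10 | methyl (2E,6E,11S,12E)-11-(dimethoxymethyl)-3,7,11-trimethylhexadeca-2,6,12,14,15-pentaenoate | C=C=C/C=C/[C@@](C)(C(OC)OC)CCC/C(C)=C/CC/C(C)=C/C(=O)OC
F4 | step 10 | methyl (2E)-5-[(1R,4aS,5S,8aS)-5-(dimethoxymethyl)-5,8a-dimethyl-2-methylidene-1,2,4a,5,6,7,8,8a-octahydronaphthalen-1-yl]-3-methylpent-2-enoate | C=C1C=C[C@@H]2[C@@](C)(C(OC)OC)CCC[C@@]2(C)[C@@H]1CC/C(C)=C/C(=O)OC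
F5 | step 10 | methyl (2E)-5-[(1R,4aS,5S,8aS)-5-formyl-5,8a-dimethyl-2-methylidene-1,2,4a,5,6,7,8,8a-octahydronaphthalen-1-yl]-3-methylpent-2-enoate | C=C1C=C[C@@H]2[C@@](C)(C=O)CCC[C@@]2(C)[C@@H]1CC/C(C)=C/C(=O)OC
F6 | step 6 | methyl (2E,6E)-3,7-dimethyldeca-2,6,9-trienoate | C=CC/C(C)=C/CC/C(C)=C/C(=O)OC
F7 | step 6 | methyl (2E,6E)-10-(9-borabicyclo[3.3.1]nonan-9-yl)-3,7-dimethyldeca-2,6-dienoate | B1(CCC/C(C)=C/CC/C(C)=C/C(=O)OC)C2CCCC1CCC2
F8 | step 6 | (2Z)-3-iodobut-2-en-1-ol | OC/C=C(\I)C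
F9 | step 6 | methyl (2E,6E,11Z)-13-hydroxy-3,7,11-trimethyltrideca-2,6,11-trienoate | OC/C=C(C)\CCC/C(C)=C/CC/C(C)=C/C(=O)OC
F10 | step 6 | methyl (2E,6E)-10-[(2R,3S)-3-(hydroxymethyl)-2-methyloxiran-2-yl]-3,7-dimethyldeca-2,6-dienoate | OC[C@@H]1O[C@]1(C)CCC/C(C)=C/CC/C(C)=C/C(=O)OC
F11 | step 6 | methyl (2E,6E)-10-[(2R,3S)-3-({[tert-butyl(dimethyl)silyl]oxy}methyl)-2-methyloxiran-2-yl]-3,7-dimethyldeca-2,6-dienoate | CC(C)(C)[Si](C)(C)OC[C@@H]1O[C@]1(C)CCC/C(C)=C/CC/C(C)=C/C(=O)OC
F12 | step 9 | methyl (2E,6E,11S,12E)-11-({[tert-butyl(dimethyl)silyl]oxy}methyl)-16-hydroxy-3,7,11-trimethylhexadeca-2,6,12-trien-14-ynoate | OCC#C/C=C/[C@@](C)(CO[Si](C)(C)C(C)(C)C)CCC/C(C)=C/CC/C(C)=C/C(=O)OC
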